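Between the alpha run and the zeta run one product holds still, a fraction of the charge times the charge. Divide alpha's dissolved fraction at 12.0 min by zeta's and time drops out, leaving 1.53, close to the inverse ratio of their charges, 1.50, while target, the smaller reading at a scatter of 0.3 percentage points, gives 1.65. The release therefore reads as zero order in the solid, and while solid is left, with coupling partner and protic impurity held at their charges, you can carry a reading to another charge of solid by the transfer ratio, the charge of the run read divided by the charge of the flask wanted, from alpha to this flask 0.500.

| setting | alpha | zeta | flask |
|---|---|---|---|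
| solid substrate | 1 M | 1.5 M | 2.0 M |
| coupling partner | 2.1 M | 2.1 M | 2.10 M |
| protic impurity | 0.040 M | 0.040 M | 0.0400 M |
| remark | run made earlier | run made earlier |  |
| time |  |  | 20 min |

| run | time / min | target / % | dissolved substrate / % |
|---|---|---|---|
| alpha | 1.00 | 0 | 3.0 |
| alpha | 1.50 | 0.2 | 4.3 |
| alpha | 2.50 | 1.1 | 5.8 |
| alpha | 4.00 | 2.2 | 8.9 |
| alpha | 8.00 | 4.8 | 15.5 |
| alpha | 12.0 | 8.4 | 20.4 |
| zeta | 1.00 | 0 | 2.6 |
| zeta | 1.50 | 0.2 | 2.7 |
| zeta | 2.50 | 0.7 | 4.3 |
| zeta | 4.00 | 1.7 | 5.6 |
| zeta | 8.00 | 3.3 | 10.1 |
| zeta | 12.0 | 5.1 | 13.3 |

(each reading ± 0.3 percentage points)

- how much target there is at 20 min, in percent of the solid substrate charged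
- concentration of dissolved substrate in solution at 20 min, in percent of saturation

- given per volume of solution although it is solid: solid substrate
- the earlier runs were read with a standard deviation of 0.3 percentage points
- steps that have been proposed: solid substrate <-> dissolved substrate; dissolved substrate + coupling partner <-> target; coupling partner + protic impurity -> quenched reagent; target <-> isomer of the product
- at the start none of the solid substrate is in solution
- dissolved substrate means what is dissolved; the solid is not counted in it

Alpha's last target, carried over, puts 4.20% in this flask at 12.0 min, and two extremes start from there. If target stopped gaining, the flask would hold that 4.20% at 20 min; if target grew as the square of time, as it does under a dissolved fraction rising on a straight line, the flask would hold 11.7%. I expect this flask between them, for alpha's target was still climbing, from 4.8% to 8.4%, while alpha's dissolved fraction rose by 4.9 points over its last span, less than the 6.6 points of the equal span before. From 4.00 min to 12.0 min time grew 3.00-fold and target 3.82-fold in alpha and 3.00-fold in zeta, less than the 9.00-fold of the square, so my own reckoning takes the straight line and commits to 7.00%.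

The forecast, holding that “solid loading barely affects dissolution”, says 8% of target, above my figure, and 51% of saturation.

The flask gives 6.36% of target, within the forecast's margin, and 41.2% of saturation, 9.8 points below the forecast.

    solid substrate ⇌ dissolved substrate, rate k1*(cs1 - [dissolved substrate]) while solid is left; crystals form when [dissolved substrate] > cs1 (solubility = 0.700 M, k = 0.0430 min⁻¹)
    dissolved substrate + coupling partner ⇌ target (K = 0.290 M⁻¹, k = 0.0760 M⁻¹ min⁻¹)
    coupling partner + protic impurity → quenched reagent (k = 7.60 M⁻¹ min⁻¹)
    target ⇌ isomer of the product (K = 0.580, k = 0.0530 min⁻¹)

Alpha at its last reading, without the scatter, holds 8.02% of target, and the transfer ratio turns that into 4.01%, while the same run with this flask's charge of solid holds 4.01%. The neighbouring flask, charged with 0.50 M of solid substrate, takes a ratio of 4.00 from this flask, so 6.36% becomes 25.4%. At 20.0 min that neighbour holds 25.4% of target, with 8.71% of its charge still solid.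

All runs are calculated with made-up constants; the scatter is artificial.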